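The earlier runs and the new flask are calculated on assumed constants, and the scatter is random.

I read these flasks at 10 min, but first I wanted the curve a flask walks along with the clock taken out.

| flask | substrate | partner | temperature | remark | time |
|---|---|---|---|---|---|
| beta | 0.29 M | 0.286 M | 110 °C | run made earlier |  |
| noon | 0.26 M | 0.286 M | 130 °C |  | 10 min |
| dawn | 1.0 M | 0.150 M | 110 °C |  | 10 min |
| spring | 0.060 M | 1.20 M | 125 °C |  | 10 min |
| autumn | 1.0 M | 0.0800 M | 95 °C |  | 10 min |
| summer | 0.40 M | 0.286 M | 95 °C |  | 10 min |
| midnight | 0.26 M | 0.286 M | 110 °C |  | 10 min |

beta run (percent of the substrate charged)

| time / s | first product / % | substrate / % |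
|---|---|---|
| 10.0 | 12.0 | 88.2 |
| 15.0 | 17.0 | 82.8 |
| 25.0 | 24.8 | 74.7 |
| 40.0 | 33.7 | 65.0 |
| 80.0 | 47.7 | 48.8 |
| 120 | 55.4 | 39.3 |

(scatter of a reading: 0.3 percentage points)

- the flasks put in order of amount of first product, in percent of the substrate charged, best first, at 10 min (noon / dawn / spring / autumn / summer / midnight)
- the same order at 2.0 min (noon / dawn / spring / autumn / summer / midnight)
- the amount of first product, in percent of the substrate charged of the flask you put first, at 10 min
- the amount of first product, in percent of the substrate charged of the flask you put last, at 10 min

- the earlier runs do not show what temperature does; that part of a forecast is a guess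

In beta, substrate and first product together fall short of the charge. So I took two steps, each with partner: substrate gives first product, and first product is lost to partner. Let s be the ratio of the second rate constant to the first, x the fraction of substrate left, and y the first product per substrate charged. Dividing the two rates removes partner and time, and the integral is closed: y = (x^s − x)/(1 − s). For small s, the missing share is about s(x − 1 − ln x). The last beta reading misses 5.30%, which gives 0.162. This s is my selectivity factor. It is a reading, with the scatter of its readings, and I guessed that temperature leaves it unchanged.

Two extremes can be solved in the head. With substrate in great excess, x stays near 1 and each partner makes one first product, so y is the charge ratio: 15.0% for dawn and 8.00% for autumn. With partner in great excess, as in spring, the loss of first product is pseudo-first-order and y falls towards zero. Beta gives 2.70 /M/min for the first step, so first product in spring has a mean lifetime of 1.90 min even before heating, shorter than 10 min. I put spring last at 10 min, but at 2.0 min I expected it still on its way down, above autumn.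

Between the extremes, the curve peaks at x = 11.4% with y = 70.3%. Taking one partner per step, reaching that peak costs 1.07 partner per substrate. Noon and midnight charge 1.10, slightly more, so on my count of two steps their margin was thin. Summer charges 0.715, less, and stops lower. At beta's rate, I reckoned that midnight would take about 11.1 min to come to that x, longer than 10 min, while noon runs hotter. So I put noon first, near 70.3%.

The forecast differs from me at the top: midnight > noon > summer > dawn > autumn > spring at 10 min, noon > midnight > summer > dawn > spring > autumn at 2.0 min, with 68% first and 0.01% last.

The flasks gave noon > midnight > summer > dawn > autumn > spring and noon > midnight > summer > dawn > spring > autumn, with 70.1% first and 0% last.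

    partner + first product → over-reaction product (k = 0.120 /M/min, Ea = 65.0 kJ/mol)
    partner + bis adduct → tris adduct (k = 7.80 /M/min, Ea = 47.0 kJ/mol)
    partner + first product → bis adduct (k = 0.400 /M/min, Ea = 63.0 kJ/mol)
    substrate + partner → first product (k = 2.90 /M/min, Ea = 70.0 kJ/mol)
    (constants at 110 °C)

Noon ended at 70.1% because partner, the limiting reagent, ran short: 0.0244% of it was left at 10.0 min, and with that shortage taken away the same run ends at 2.19%. Noon left 14.0% of its substrate, more than the 11.4% of my peak, and the curve at that x gives 70.1%. A neighbour of noon with 0.16 M of substrate has 1.79 equiv of partner and left 0.94% of its substrate. There the curve gives 54.9%, and that flask held 55.0%.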